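## The problem

Target 14 is two identical hydroxyquinone rings joined through an unbranched chain of thirteen methylene carbons (c1 to c13). The ring atoms are numbered C1 (carbonyl), C2 (methoxy), C3 (methyl), C4 (carbonyl), C5 (hydroxyl) and C6 (tether). There is no stereocentre and no alkene geometry, so nothing has to be induced by anything else. The difficulty lies in placing four different substituents around each fully substituted ring and in making two aryl-to-chain connections without a statistical mixture. The 5-hydroxyquinone is a vinylogous carboxylic acid: it is acidic, chelates metals, is attacked by bases and nucleophiles and cannot coexist with organometallic reagents, so it has to be unveiled last from an aromatic precursor. At the arene oxidation level each ring gains a mirror plane through C3 and C6, with two equivalent oxygens flanking the tether carbon and two equivalent methoxy groups flanking the methyl group; this removes every regiochemical question from ring functionalisation and from the closing oxidation. The feature that opens the key step is that c1 sits on C6 next to the C5 oxygen: C5–O, C6 and c1 are the three atoms of an ortho-quinone methide, so c1 can be made electrophilic and the c1–c2 bond, with its twin c12–c13, formed by a carbon nucleophile. Since the two chain ends are identical, one eleven-carbon bis-nucleophile can supply c2 to c12 in a single two-directional operation, and what remains is chemoselectivity: the transient quinone methide must be captured at carbon faster than it dimerises, and the aryl tert-butyl carbonates that trigger it must survive a Grignard reagent.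

## Retrosynthesis

**14 ⇒ 13.** No skeletal bond is cut. Each quinone is traced back to the 4-methoxyphenol ring of bis-resorcinol 13, in which the C1 oxygen is still a methyl ether and C5–OH is a phenol. The neighbouring option, a dimethoxyquinone hydrolysed at one ether, would have to distinguish two vinylogous esters. In 13 the two phenols of a ring are mirror images, so oxidation has one outcome. The forward step must remove two electrons and one methanol per ring and then stop.

**13 ⇒ 12.** The two free phenols are re-masked as tert-butyl carbonates. Compound 12 carries one carbonate and one free phenol per ring because that is what the key step leaves behind, so no extra protecting-group logic is needed. The forward step is a plain acidolysis on rings that have no free C–H.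

**12 ⇒ 7 + 9 (through 10 and 11).** The c1–c2 and c12–c13 bonds are cut.
- Cutting at C6–c1 instead would ask a hexasubstituted arylmetal, flanked by two oxygens, to displace a C13 dielectrophile; that substitution is sluggish and the chain is less available.
- Cutting inside the chain would need an sp3–sp3 coupling with no polarity bias.
- The chosen cut uses the innate polarity of the ring: benzylic alcohol 7 releases quinone methide 10, and each C–Mg terminus of bis-Grignard 9 adds to its methylene, first giving mono-adduct 11 and then 12.
- The precursors are one achiral arene, used twice, and a C11 chain.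
- The forward reaction must release 10 slowly in the presence of 9 and must favour conjugate addition over attack at a carbonate.

**9 ⇒ 8.** Both C–Mg bonds come from the C–Br bonds of commercial dibromide 8 by magnesium insertion.

**7 ⇒ 6 ⇒ 5.** These are functional-group changes only. Alcohol 7 comes from aldehyde 6 by a reduction that never passes through a free alkoxide, and the carbonates of 6 are placed on the two phenols of dihydroxy aldehyde 5. Putting the carbonates on at the aldehyde stage avoids having to tell phenolic from benzylic hydroxyl groups.

**5 ⇒ 4.** The C6–c1 bond is cut, with c1 entering as a formyl carbon. Resorcinol 4 has a single ring C–H, and it lies between the two hydroxyl groups, so an ortho-directed formylation cannot give a regioisomer. The forward step must formylate a crowded, very electron-rich position without condensing two arenes.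

**4 ⇒ 3 ⇒ 2 ⇒ 1.** The two C–O bonds flanking C6 are traced back to C–B bonds in bis-boronate 3, to C–Br bonds in dibromide 2, and to the C–H bonds of commercial 1. In 1 the two methoxy groups direct both brominations to the required carbons. Each step is a standard arene operation and the mirror symmetry is kept throughout.

## Roads not taken

**Alternative 1:** biomimetic double aldol aromatisation.
- **Cut:** in each ring, the bond between tether-bearing C6 and its ortho ring carbon.
- **Forward key step:** mild aqueous base cyclises the bis(triketo ester) A1, each C2 methylene attacking the chain ketone, to the bis(resorcylate) A2.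
- **Merits:** both benzene rings are built from an open chain in one mild operation without organometallic reagents, and the tether with two ring carbons comes in one piece from a long-chain diacid derivative.
- **Weak points:**
  - A2 does not carry the oxygen pattern of the target. The tether carbon is flanked by an ester carbon and a ring C–H where two oxygens are needed.
  - After the key step there would follow decarboxylation, two ring oxygenations and differentiation of the oxygens, all twice.
  - A1 is a doubly enolisable polyketone with competing cyclisation modes (Claisen-type closure, pyrone formation), and any inefficiency is squared in the two-directional version.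
- **Comparison:** the chosen plan takes the full oxygen pattern from simple arene chemistry and needs two steps after the key step. Alternative 1 is superior only in avoiding metals and protecting groups, and that does not make up for the long post-aromatisation sequence.

**Alternative 2:** electroreductive double decarboxylative coupling.
- **Cut:** c3–c4 and c10–c11.
- **Forward key step:** cathodic reduction with NiCl2·6H2O and 2,2':6',2''-terpyridine against a magnesium anode couples two molecules of the aryl butanoate redox-active ester A3 with the bis(N-hydroxyphthalimide) ester of nonanedioic acid A4, giving A5 with loss of four CO2.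
- **Merits:** the conditions are mild and tolerate acetal protection, the central chain is a commodity diacid, and A5 is robust. A5 is two steps from the target, since acid would take it to 13.
- **Weak points:**
  - Both partners are unactivated primary alkyl radicals or alkylnickel species, so there is no intrinsic cross-selectivity.
  - Homocoupling of A3 and oligomerisation of A4 compete, and the demand is doubled by the two ends of A4.
  - A3 still requires a carbon–carbon bond at the same crowded ring carbon, now with three further chain carbons to install and activate, so the arene work is not shortened.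
- **Comparison:** the chosen plan gets its cross-selectivity from polarity (electrophilic quinone methide, nucleophilic Grignard), so like-with-like coupling is not a built-in outcome. Alternative 2 is better in avoiding a short-lived intermediate and carbonate-sensitive organometallics; the chosen plan sets against this a shorter route to the aryl partner and a polarity-matched bond formation.

**Alternative 3:** two-directional cyclobutenone ring expansion.
- **Cut:** the C1–C2 bond of each ring.
- **Forward key step:** heating the bis(4-alkenyl-4-hydroxycyclobutenone) A6 opens both four-membered rings to dienylketenes that close by 6π electrocyclisation to the bis-hydroquinone A7.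
- **Merits:** the ring substituents are programmed by the order of additions to a squaric ester. A7 already has every oxygen in place, so only oxidation and removal of the isopropyl group would remain. On paper this road is probably as short as the chosen one, or shorter, and it is the most elegant answer to the substitution problem.
- **Weak points:**
  - It needs a thirteen-carbon bis-organometallic chain, which is less available than the C11 dibromide.
  - It needs a β-methoxy alkenyllithium that is not routine to prepare or handle.
  - Four regioselective carbonyl additions are required, and A6 forms as a diastereomer mixture.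
  - The end game must cleave the isopropyl ether of a quinone selectively beside a methyl ether.
- **Comparison:** Alternative 3 is better in step count after ring formation and in regiochemical programming. The chosen plan sets against it commercial reagents throughout, ordinary arene chemistry in which mirror symmetry makes regiochemistry a non-issue, and a final oxidation whose every pathway converges on the target.

Key step: step 8

Assumption: the tether is read as thirteen CH2 groups and the molecule is achiral, so no stereodescriptors are needed. Di-tert-butyl dicarbonate, N-bromosuccinimide and bis(pinacolato)diboron are treated as commercial reagents.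

## Route

Step 1
Reactants: 1 2,6-dimethoxytoluene
Product: 2 1,5-dibromo-2,4-dimethoxy-3-methylbenzene
Conditions: NBS (2.2 equiv), MeCN, 0 → 50 °C
Reagents that add atoms: N-bromosuccinimide, O=C1CCC(=O)N1Br
Why: Electrophilic aromatic bromination; the two carbons next to the methoxy groups are each ortho to one methoxy and para to the other, while the carbon para to methyl is meta to both, so both bromines should enter beside the methoxy groups, and the polar medium without initiator spares the benzylic methyl.

Step 2
Reactants: 2 1,5-dibromo-2,4-dimethoxy-3-methylbenzene
Product: 3 2,2'-(4,6-dimethoxy-5-methyl-1,3-phenylene)bis(4,4,5,5-tetramethyl-1,3,2-dioxaborolane)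
Conditions: B2pin2 (2.6 equiv), PdCl2(dppf) (5 mol %; dppf = 1,1'-bis(diphenylphosphino)ferrocene), KOAc (6 equiv), 1,4-dioxane, 90 °C
Reagents that add atoms: bis(pinacolato)diboron, CC1(C)OB(OC1(C)C)B1OC(C)(C)C(C)(C)O1
Why: Miyaura borylation; each C–Br bond undergoes oxidative addition, acetate-assisted transmetalation from the diboron reagent and reductive elimination, and the weak base KOAc keeps the ortho-methoxy arylboronates from coupling further.

Step 3
Reactants: 3 2,2'-(4,6-dimethoxy-5-methyl-1,3-phenylene)bis(4,4,5,5-tetramethyl-1,3,2-dioxaborolane)
Product: 4 4,6-dimethoxy-5-methylbenzene-1,3-diol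
Conditions: 30% aq H2O2, 2 M NaOH, THF, 0 °C, argon; Na2S2O3, then 1 M HCl
Reagents that add atoms: hydrogen peroxide, OO
Why: Boronate oxidation; hydroperoxide adds to boron, the aryl group shifts from boron to oxygen and the borate is hydrolysed, so each boron is replaced by hydroxyl at the same carbon, and cold oxygen-free handling with a reductive quench protects the electron-rich resorcinol.

Step 4
Reactants: 4 4,6-dimethoxy-5-methylbenzene-1,3-diol
Product: 5 2,6-dihydroxy-3,5-dimethoxy-4-methylbenzaldehyde
Conditions: MgCl2 (3 equiv), Et3N (6 equiv), (CH2O)n (8 equiv), MeCN, 80 °C, argon; 1 M HCl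
Reagents that add atoms: formaldehyde (as paraformaldehyde), C=O
Why: Casnati–Skattebøl magnesium-mediated ortho-formylation; the magnesium phenoxide delivers formaldehyde to the ortho carbon through a cyclic transition state and a second formaldehyde oxidises the benzylic alkoxide by hydride transfer, and since the only ring C–H of 4 lies ortho to both phenoxides no regioisomer is possible.

Step 5
Reactants: 5 2,6-dihydroxy-3,5-dimethoxy-4-methylbenzaldehyde
Product: 6 di-tert-butyl (2-formyl-4,6-dimethoxy-5-methyl-1,3-phenylene) bis(carbonate)
Conditions: Boc2O (2.5 equiv), i-Pr2NEt (3 equiv), DMAP (10 mol %), CH2Cl2, 0 °C → rt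
Reagents that add atoms: di-tert-butyl dicarbonate, CC(C)(C)OC(=O)OC(=O)OC(C)(C)C
Why: DMAP-catalysed O-acylation of phenols to aryl tert-butyl carbonates; the two hydroxyl groups are equivalent and the aldehyde and methyl ethers are inert under these conditions.

Step 6
Reactants: 6 di-tert-butyl (2-formyl-4,6-dimethoxy-5-methyl-1,3-phenylene) bis(carbonate)
Product: 7 [2,6-bis(tert-butoxycarbonyloxy)-3,5-dimethoxy-4-methylphenyl]methanol
Conditions: BH3·THF (1.2 equiv), THF, −10 → 0 °C; MeOH, then pH 7 buffer, 0 °C
Reagents that add atoms: none
Why: Electrophilic borane reduction of an aldehyde; hydride is delivered within a neutral complex and the product is held as an alkoxyborane and not as a free alkoxide, so the base-triggered carbonate transfer that an anionic hydride would start should not occur, and aryl carbonates are not reduced by BH3 at this temperature.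

Step 7
Reactants: 8 1,11-dibromoundecane
Product: 9 undecane-1,11-diylbis(magnesium bromide)
Conditions: Mg turnings (4 equiv, I2-activated), THF, 45 °C, slow addition of 8; titrated before use
Reagents that add atoms: magnesium, [Mg]
Why: Grignard formation by insertion of magnesium into both primary C–Br bonds; eleven carbons separate the termini, so cyclisation does not compete, and slow addition to excess metal limits Wurtz coupling.

Step 8
Reactants: 7 [2,6-bis(tert-butoxycarbonyloxy)-3,5-dimethoxy-4-methylphenyl]methanol (2.3 equiv); 9 undecane-1,11-diylbis(magnesium bromide) (1.0 equiv)
Product: 12 di-tert-butyl [tridecane-1,13-diylbis(3-hydroxy-4,6-dimethoxy-5-methyl-2,1-phenylene)] bis(carbonate), via o-quinone methide 10 (not isolated), via mono-adduct Grignard 11 (not isolated)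
Conditions: 7, t-BuMgCl (1.0 equiv per 7), THF, −78 °C, 10 min; then 9 in THF, −78 → 0 °C over 3 h; sat. aq NH4Cl
Reagents that add atoms: none
Why: t-BuMgCl removes the hydroxyl proton of 7 at −78 °C; on warming, the magnesium alkoxide attacks the neighbouring aryl carbonate, the Boc group moves to the benzylic oxygen, and the phenoxide so released expels tert-butyl carbonate in a 1,4-elimination to give o-quinone methide 10. Each C–Mg terminus of 9 then adds to the exocyclic methylene of 10 in a conjugate addition driven by re-aromatisation, first giving 11 and then, with a second molecule of 10, the bis-phenoxide of 12; these are the c1–c2 and c12–c13 bonds. The closest known reaction type is the addition of Grignard reagents to o-quinone methides generated at low temperature from O-Boc salicyl alcohols by this anionic carbonate transfer and elimination; using an α,ω-bis-Grignard reagent applies it at both chain ends. No ring is closed and no stereocentre is created. Because 7 is symmetric about its methyl/hydroxymethyl axis, either carbonate can migrate with the same result, and the step frees exactly the phenol that flanks the tether while the other stays masked. The selectivity needed is conjugate addition over attack at a carbonate carbonyl and over self-reaction of 10; it is secured because 10 forms only gradually as the mixture warms, with the nucleophile already present, and because the surviving tert-butyl carbonate is flanked by a methoxy group and the newly alkylated carbon and is far less electrophilic than the quinone methide. A slight excess of 7 ensures that both termini of 9 end in carbon–carbon bonds and not in proton quench.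

Step 9
Reactants: 12 di-tert-butyl [tridecane-1,13-diylbis(3-hydroxy-4,6-dimethoxy-5-methyl-2,1-phenylene)] bis(carbonate)
Product: 13 2,2'-(tridecane-1,13-diyl)bis(4,6-dimethoxy-5-methylbenzene-1,3-diol)
Conditions: CF3CO2H/CH2Cl2 (1:4), 0 °C → rt, argon
Reagents that add atoms: none
Why: Acidolysis of aryl tert-butyl carbonates by loss of the tert-butyl cation and decarboxylation; the rings have no free C–H, so ring tert-butylation cannot occur, and the methyl ethers and the alkyl tether are stable.

Step 10
Reactants: 13 2,2'-(tridecane-1,13-diyl)bis(4,6-dimethoxy-5-methylbenzene-1,3-diol)
Product: 14 6,6'-(tridecane-1,13-diyl)bis(5-hydroxy-2-methoxy-3-methylcyclohexa-2,5-diene-1,4-dione)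
Conditions: PhI(OAc)2 (2.2 equiv), MeCN/THF/H2O (4:2:1), 0 °C
Reagents that add atoms: water, O
Why: Hypervalent-iodine oxidative demethylation of a 4-methoxyphenol; the phenol binds to iodine, water attacks the methoxy-bearing para carbon and the hemiketal loses methanol to give the quinone, while the second hydroxyl becomes the vinylogous acid. Because each ring of 13 has a mirror plane, engagement of either phenol, and attack para or ortho (the ortho-quinone tautomerises), should lead to the same hydroxyquinone, which is electron-poor and resists a second oxidation.

## Compound list

1 | 2,6-dimethoxytoluene | Cc1c(OC)cccc1OC | starting material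
2 | 1,5-dibromo-2,4-dimethoxy-3-methylbenzene | Cc1c(OC)c(Br)cc(Br)c1OC | intermediate
3 | 2,2'-(4,6-dimethoxy-5-methyl-1,3-phenylene)bis(4,4,5,5-tetramethyl-1,3,2-dioxaborolane) | Cc1c(OC)c(B2OC(C)(C)C(C)(C)O2)cc(B2OC(C)(C)C(C)(C)O2)c1OC | intermediate
4 | 4,6-dimethoxy-5-methylbenzene-1,3-diol | Cc1c(OC)c(O)cc(O)c1OC | intermediate
5 | 2,6-dihydroxy-3,5-dimethoxy-4-methylbenzaldehyde | Cc1c(OC)c(O)c(C=O)c(O)c1OC | intermediate
6 | di-tert-butyl (2-formyl-4,6-dimethoxy-5-methyl-1,3-phenylene) bis(carbonate) | Cc1c(OC)c(OC(=O)OC(C)(C)C)c(C=O)c(OC(=O)OC(C)(C)C)c1OC | intermediate
7 | [2,6-bis(tert-butoxycarbonyloxy)-3,5-dimethoxy-4-methylphenyl]methanol | CC(C)(C)OC(=O)Oc1c(CO)c(OC(=O)OC(C)(C)C)c(OC)c(C)c1OC | intermediate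
8 | 1,11-dibromoundecane | BrCCCCCCCCCCCBr | starting material
9 | undecane-1,11-diylbis(magnesium bromide) | Br[Mg]CCCCCCCCCCC[Mg]Br | intermediate
10 | tert-butyl (2,4-dimethoxy-3-methyl-6-methylidene-5-oxocyclohexa-1,3-dien-1-yl) carbonate (o-quinone methide, not isolated) | C=C1C(=O)C(OC)=C(C)C(OC)=C1OC(=O)OC(C)(C)C | intermediate
11 | bromomagnesium 2-[12-(bromomagnesio)dodecyl]-3-(tert-butoxycarbonyloxy)-4,6-dimethoxy-5-methylphenoxide (mono-adduct, not isolated) | CC(C)(C)OC(=O)Oc1c(OC)c(C)c(OC)c(O[Mg]Br)c1CCCCCCCCCCCC[Mg]Br | intermediate
12 | di-tert-butyl [tridecane-1,13-diylbis(3-hydroxy-4,6-dimethoxy-5-methyl-2,1-phenylene)] bis(carbonate) | CC(C)(C)OC(=O)Oc1c(OC)c(C)c(OC)c(O)c1CCCCCCCCCCCCCc1c(O)c(OC)c(C)c(OC)c1OC(=O)OC(C)(C)C | intermediate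
13 | 2,2'-(tridecane-1,13-diyl)bis(4,6-dimethoxy-5-methylbenzene-1,3-diol) | COc1c(C)c(OC)c(O)c(CCCCCCCCCCCCCc2c(O)c(OC)c(C)c(OC)c2O)c1O | intermediate
14 | 6,6'-(tridecane-1,13-diyl)bis(5-hydroxy-2-methoxy-3-methylcyclohexa-2,5-diene-1,4-dione) | COC1=C(C)C(=O)C(O)=C(CCCCCCCCCCCCCC2=C(O)C(=O)C(C)=C(OC)C2=O)C1=O | target

## Step count and risks

Total step count: 10. Longest linear sequence: 9 steps (steps 1 to 6, then 8, 9 and 10, from 1 to 14); step 7 is a one-step side branch from 8.

**Step 8 (key step).**
- What may go wrong:
  - Self-reaction of the quinone methide (dimerisation or oligomerisation) as the concentration of C–Mg termini falls in the second half of the reaction.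
  - Acylation of the Grignard reagent by a carbonate carbonyl.
  - Proton quench of one terminus, which leaves singly arylated chains.
  - Capture of CO2 set free if the expelled tert-butyl carbonate fragments.
- Fallback: an olefination approach that sets out from 5 and 8 and comes back to the route at 13.
  - Aldehyde 5 is benzylated (benzyl bromide, K2CO3, DMF) to 2,6-bis(benzyloxy)-3,5-dimethoxy-4-methylbenzaldehyde F1.
  - Dibromide 8 is heated with triphenylphosphine to give undecane-1,11-diylbis(triphenylphosphonium) dibromide F2.
  - The bis-ylide from F2 (NaN(SiMe3)2, THF, −78 °C → rt) undergoes a double Wittig reaction with two molecules of F1 to give 1,13-bis[2,6-bis(benzyloxy)-3,5-dimethoxy-4-methylphenyl]trideca-1,12-diene F3 as a mixture of alkene isomers.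
  - Hydrogen over palladium on carbon (Pd/C) then saturates both alkenes and cleaves the four benzyl ethers in one operation, giving 13.

**Step 4.**
- What may go wrong: 4 is extremely electron-rich and its reacting carbon is flanked on both sides, so condensation of the intermediate benzylic alkoxide with a second arene (diarylmethane formation), O-alkylation by formaldehyde, or air oxidation under the basic hot conditions may compete with formylation.
- Fallback: a directed-metalation approach that sets out from 4 and comes back at 5.
  - Both phenols are protected with chloromethyl methyl ether and i-Pr2NEt to give 1,5-bis(methoxymethoxy)-2,4-dimethoxy-3-methylbenzene F4.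
  - Lithiation between the two acetal oxygens (n-BuLi, TMEDA, THF, 0 °C) and quenching with DMF give 2,6-bis(methoxymethoxy)-3,5-dimethoxy-4-methylbenzaldehyde F5.
  - HCl in methanol removes both acetals to give 5.

**Step 10.**
- What may go wrong: over-oxidation or oxidative coupling of the doubly phenolic rings of 13, and loss of material through air oxidation of 13 during handling.
- Fallback: a change in the order of events, setting out from 12 and coming back at 14.
  - PhI(OAc)2 in wet acetonitrile oxidises 12, in which only one phenol per ring is free and its para carbon bears a methoxy group, to 1,13-bis[2-(tert-butoxycarbonyloxy)-5-methoxy-4-methyl-3,6-dioxocyclohexa-1,4-dien-1-yl]tridecane F6.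
  - CF3CO2H in CH2Cl2 then cleaves the two enol carbonates to give 14.

**Step 2.**
- What may go wrong: incomplete borylation of the second bromide and protodeboronation of the ortho-methoxy arylboronates, which would carry mono-functionalised material into step 3.
- Fallback: a direct carbon–oxygen coupling that sets out from 2 and comes back at 4, bypassing 3. Palladium-catalysed hydroxylation of both C–Br bonds with KOH (Pd2(dba)3, 2-di-tert-butylphosphino-2',4',6'-triisopropylbiphenyl, 1,4-dioxane/H2O, 100 °C, then acid) gives 4 without any new intermediate.

## Further compounds

F1 | step 8 | 2,6-bis(benzyloxy)-3,5-dimethoxy-4-methylbenzaldehyde | O=Cc1c(OCc2ccccc2)c(OC)c(C)c(OC)c1OCc1ccccc1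
F2 | step 8 | undecane-1,11-diylbis(triphenylphosphonium) dibromide | [Br-].[Br-].c1ccc(cc1)[P+](CCCCCCCCCCC[P+](c1ccccc1)(c1ccccc1)c1ccccc1)(c1ccccc1)c1ccccc1
F3 | step 8 | 1,13-bis[2,6-bis(benzyloxy)-3,5-dimethoxy-4-methylphenyl]trideca-1,12-diene (mixture of alkene isomers) | COc1c(C)c(OC)c(OCc2ccccc2)c(C=CCCCCCCCCCC=Cc2c(OCc3ccccc3)c(OC)c(C)c(OC)c2OCc2ccccc2)c1OCc1ccccc1
F4 | step 4 | 1,5-bis(methoxymethoxy)-2,4-dimethoxy-3-methylbenzene | COCOc1cc(OCOC)c(OC)c(C)c1OC
F5 | step 4 | 2,6-bis(methoxymethoxy)-3,5-dimethoxy-4-methylbenzaldehyde | COCOc1c(C=O)c(OCOC)c(OC)c(C)c1OC
F6 | step 10 | 1,13-bis[2-(tert-butoxycarbonyloxy)-5-methoxy-4-methyl-3,6-dioxocyclohexa-1,4-dien-1-yl]tridecane | CC(C)(C)OC(=O)OC1=C(CCCCCCCCCCCCCC2=C(OC(=O)OC(C)(C)C)C(=O)C(C)=C(OC)C2=O)C(=O)C(OC)=C(C)C1=O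
F0 | step 2 | none | none
A1 | alternative 1 | dimethyl 4,24-dimethyl-3,5,7,21,23,25-hexaoxoheptacosanedioate (mixture of stereoisomers and enol forms) | COC(=O)CC(=O)C(C)C(=O)CC(=O)CCCCCCCCCCCCCC(=O)CC(=O)C(C)C(=O)CC(=O)OC
A2 | alternative 1 | dimethyl 6,6'-(tridecane-1,13-diyl)bis(2,4-dihydroxy-3-methylbenzoate) | COC(=O)c1c(O)c(C)c(O)cc1CCCCCCCCCCCCCc1cc(O)c(C)c(O)c1C(=O)OC
A3 | alternative 2 | 1,3-dioxoisoindolin-2-yl 4-[2,6-bis(methoxymethoxy)-3,5-dimethoxy-4-methylphenyl]butanoate | COCOc1c(CCCC(=O)ON2C(=O)c3ccccc3C2=O)c(OCOC)c(OC)c(C)c1OC
A4 | alternative 2 | bis(1,3-dioxoisoindolin-2-yl) nonanedioate | O=C(CCCCCCCC(=O)ON1C(=O)c2ccccc2C1=O)ON1C(=O)c2ccccc2C1=O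
A5 | alternative 2 | 1,13-bis[2,6-bis(methoxymethoxy)-3,5-dimethoxy-4-methylphenyl]tridecane | COCOc1c(CCCCCCCCCCCCCc2c(OCOC)c(OC)c(C)c(OC)c2OCOC)c(OCOC)c(OC)c(C)c1OC
A6 | alternative 3 | 2,2'-(tridecane-1,13-diyl)bis[4-hydroxy-3-isopropoxy-4-(1-methoxyprop-1-en-2-yl)cyclobut-2-en-1-one] (mixture of diastereomers, alkene geometry not fixed) | COC=C(C)C1(O)C(OC(C)C)=C(CCCCCCCCCCCCCC2=C(OC(C)C)C(O)(C(C)=COC)C2=O)C1=O
A7 | alternative 3 | 6,6'-(tridecane-1,13-diyl)bis(5-isopropoxy-2-methoxy-3-methylbenzene-1,4-diol) | COc1c(C)c(O)c(OC(C)C)c(CCCCCCCCCCCCCc2c(OC(C)C)c(O)c(C)c(OC)c2O)c1O
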